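**Retrosynthetic overview**

1. The free phenol is unmasked last (fluoride). Before that, the side chain is cut at the C‑5′–C‑6′ bond (hexadienyl chain numbered from the chroman), which gives a β‑cyclogeranyl nucleophile and a (2Z,4E)‑dienyl bromide that already carries the chroman.
2. The enabling feature: C‑6′ (the exocyclic CH2 on C‑1 of the trimethylcyclohexene) and C‑5′ (the CH2 on the methyl‑bearing carbon of the Z‑olefin) are both primary allylic carbons. The bond is the central σ‑bond of the 1,5‑diene ring‑C2(CH3)=ring‑C1–CH2–CH2–C(CH3)=CH, so an α,α′ allyl–allyl coupling can make it, and the fully substituted ring C‑2 blocks γ‑attack.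
3. The dienyl bromide comes from the (2Z,4E)‑dienol, made by Suzuki–Miyaura coupling of an (E)‑alkenylboronate (from the chroman‑2‑carbaldehyde) with (Z)‑3‑iodo‑2‑methylprop‑2‑en‑1‑ol; the Z‑olefin is thus fixed before the union.
4. The chroman is the only ring formed in the route (O1–C8a bond, Pd‑catalysed aryl etherification of a tertiary alcohol). Its stereocentre comes from (S)‑2‑methylglycidol and no bond to it is broken.
5. Order of rings: benzene ring purchased, then the pyran ring of the chroman (step 5); the cyclohexene is purchased as β‑cyclocitral.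

Key step: step 14

Remark: compounds 1, 4, 12 and 18 and all named reagents are taken as purchasable; the phenol is carried as its triisopropylsilyl ether because the tertiary dienylic aryl ether of the target would not tolerate an acidic deprotection.

**Route**

Step 1
Reactants: 1 4-bromo-3-methylphenol
Product: 2 (4-bromo-3-methylphenoxy)triisopropylsilane
Conditions: TIPSCl, imidazole, DMF, rt
Reagents that add atoms: triisopropylsilyl chloride, CC(C)[Si](Cl)(C(C)C)C(C)C
Why: Imidazole-promoted O-silylation of a phenol; the TIPS ether should survive the Grignard, carbonate, mild-acid and aqueous-phosphate steps and is removable by fluoride at the end.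

Step 2
Reactants: 2 (4-bromo-3-methylphenoxy)triisopropylsilane
Product: 3 [4-bromo-3-(bromomethyl)phenoxy]triisopropylsilane
Conditions: NBS, AIBN (cat.), PhCF3, 85 °C
Reagents that add atoms: N-bromosuccinimide, O=C1CCC(=O)N1Br
Why: Wohl–Ziegler benzylic bromination; radical-chain conditions in a non-polar solvent should favour the benzylic C–H over ring bromination.

Step 3
Reactants: 4 (S)-2-methylglycidol
Product: 5 tert-butyldimethyl{[(2R)-2-methyloxiran-2-yl]methoxy}silane
Conditions: TBSCl, imidazole, CH2Cl2, 0 °C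
Reagents that add atoms: tert-butyldimethylsilyl chloride, CC(C)(C)[Si](C)(C)Cl
Why: O-silylation without strong base, so no alkoxide is formed that could scramble the epoxide by Payne rearrangement; no bond at the stereocentre is touched, and the descriptor changes from S to R only because CH2OSi outranks the oxirane CH2.

Step 4
Reactants: 3 [4-bromo-3-(bromomethyl)phenoxy]triisopropylsilane, 5 tert-butyldimethyl{[(2R)-2-methyloxiran-2-yl]methoxy}silane
Product: 7 (2R)-4-[2-bromo-5-(triisopropylsilyloxy)phenyl]-1-(tert-butyldimethylsilyloxy)-2-methylbutan-2-ol, via benzylic Grignard reagent 6 (not isolated)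
Conditions: Mg, Et2O, 0 °C (slow addition of 3); then 5, CuI (10 mol%), THF, −30 to 0 °C; aq. NH4Cl
Reagents that add atoms: magnesium, [Mg]
Why: Magnesium inserts into the benzylic C–Br bond much faster than into the aryl C–Br bond, and the copper-catalysed Grignard opening of a 2,2-disubstituted epoxide takes place at the unsubstituted CH2 (SN2), so the carbinol stereocentre is carried over from 5 unchanged.

Step 5
Reactants: 7 (2R)-4-[2-bromo-5-(triisopropylsilyloxy)phenyl]-1-(tert-butyldimethylsilyloxy)-2-methylbutan-2-ol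
Product: 8 tert-butyldimethyl{[(2R)-2-methyl-6-(triisopropylsilyloxy)-3,4-dihydro-2H-chromen-2-yl]methoxy}silane
Conditions: Pd(OAc)2 (3 mol%), 2-(di-tert-butylphosphino)-1,1′-binaphthyl (4 mol%), Cs2CO3, toluene, 80 °C
Reagents that add atoms: none
Why: Intramolecular Pd-catalysed aryl etherification (Buchwald–Hartwig-type C–O coupling) closes the six-membered ring; a tertiary alkoxide has no carbinol hydrogen for β-hydride elimination, and only the O–H bond reacts, so the configuration is retained.

Step 6
Reactants: 8 tert-butyldimethyl{[(2R)-2-methyl-6-(triisopropylsilyloxy)-3,4-dihydro-2H-chromen-2-yl]methoxy}silane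
Product: 9 [(2R)-2-methyl-6-(triisopropylsilyloxy)-3,4-dihydro-2H-chromen-2-yl]methanol
Conditions: CSA (0.2 equiv), MeOH/CH2Cl2 1:1, rt
Reagents that add atoms: none
Why: Acid-catalysed methanolysis should cleave the alkyl TBS ether selectively, since aryl silyl ethers (here the bulkier TIPS) are much more stable to acid.

Step 7
Reactants: 9 [(2R)-2-methyl-6-(triisopropylsilyloxy)-3,4-dihydro-2H-chromen-2-yl]methanol
Product: 10 (2R)-2-methyl-6-(triisopropylsilyloxy)-3,4-dihydro-2H-chromene-2-carbaldehyde
Conditions: Dess–Martin periodinane, CH2Cl2, rt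
Reagents that add atoms: none
Why: Dess–Martin oxidation of a neopentyl-type primary alcohol; the aldehyde has no α-hydrogen, so the stereocentre cannot epimerise.

Step 8
Reactants: 10 (2R)-2-methyl-6-(triisopropylsilyloxy)-3,4-dihydro-2H-chromene-2-carbaldehyde
Product: 11 2-{(E)-2-[(2R)-2-methyl-6-(triisopropylsilyloxy)-3,4-dihydro-2H-chromen-2-yl]ethenyl}-4,4,5,5-tetramethyl-1,3,2-dioxaborolane
Conditions: CH2(Bpin)2, LiTMP (from TMP and n-BuLi), THF, 0 °C; then 10, −78 °C to rt
Reagents that add atoms: bis[(pinacolato)boryl]methane, CC1(C)OB(CB2OC(C)(C)C(C)(C)O2)OC1(C)C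
Why: Boron-Wittig olefination; the α-boryl carbanion adds to the aldehyde and syn B–O elimination should give the trans-alkenylboronate, the bulky α-quaternary substituent favouring E.

Step 9
Reactants: 12 prop-2-yn-1-ol
Product: 14 (Z)-3-iodo-2-methylprop-2-en-1-ol, via chelated alkenylmagnesium alkoxide 13 (not isolated)
Conditions: MeMgBr (2.5 equiv), CuI (10 mol%), THF/Et2O, −10 °C to rt; then I2, 0 °C; aq. Na2S2O3
Reagents that add atoms: methylmagnesium bromide, C[Mg]Br; iodine, II
Why: Copper-catalysed carbomagnesiation of the magnesium propargylate places methyl on the internal carbon and magnesium on the terminus cis to the CH2O group within a five-membered chelate, and iodinolysis with retention should give the Z-iodide.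

Step 10
Reactants: 11 2-{(E)-2-[(2R)-2-methyl-6-(triisopropylsilyloxy)-3,4-dihydro-2H-chromen-2-yl]ethenyl}-4,4,5,5-tetramethyl-1,3,2-dioxaborolane, 14 (Z)-3-iodo-2-methylprop-2-en-1-ol
Product: 15 (2Z,4E)-2-methyl-5-[(2R)-2-methyl-6-(triisopropylsilyloxy)-3,4-dihydro-2H-chromen-2-yl]penta-2,4-dien-1-ol
Conditions: Pd(dppf)Cl2 (5 mol%), 3 M aq. K3PO4, THF, 45 °C
Reagents that add atoms: none
Why: Suzuki–Miyaura alkenyl–alkenyl coupling proceeds with retention at both sp2 carbons, so the E-boronate and the Z-iodide should give the (2Z,4E)-dienol directly.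

Step 11
Reactants: 15 (2Z,4E)-2-methyl-5-[(2R)-2-methyl-6-(triisopropylsilyloxy)-3,4-dihydro-2H-chromen-2-yl]penta-2,4-dien-1-ol
Product: 17 {[(2R)-2-[(1E,3Z)-5-bromo-4-methylpenta-1,3-dien-1-yl]-2-methyl-3,4-dihydro-2H-chromen-6-yl]oxy}triisopropylsilane, via allylic mesylate 16 (not isolated)
Conditions: MsCl, Et3N, THF, −40 °C; then LiBr, THF, −40 to 0 °C; cold non-acidic work-up, used at once
Reagents that add atoms: methanesulfonyl chloride, CS(=O)(=O)Cl; lithium bromide, [Li+].[Br-]
Why: Mesylation followed by SN2 displacement with bromide at the primary allylic carbon under cold, acid-free conditions should avoid ionisation of the dienyl system and of the tertiary dienylic aryl ether, keeping the Z-olefin.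

Step 12
Reactants: 18 β-cyclocitral
Product: 19 β-cyclogeraniol
Conditions: NaBH4, MeOH, 0 °C
Reagents that add atoms: none
Why: Borohydride 1,2-reduction of an enal whose β-carbon is fully substituted, so conjugate reduction should not compete.

Step 13
Reactants: 19 β-cyclogeraniol
Product: 20 β-cyclogeranyl chloride
Conditions: PPh3, NCS, THF, 0 °C to rt
Reagents that add atoms: N-chlorosuccinimide, O=C1CCC(=O)N1Cl
Why: Appel-type chlorination by SN2 at the primary allylic carbon; SN2′ attack would have to occur at the fully substituted ring carbon.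

Step 14
Reactants: 20 β-cyclogeranyl chloride, 17 {[(2R)-2-[(1E,3Z)-5-bromo-4-methylpenta-1,3-dien-1-yl]-2-methyl-3,4-dihydro-2H-chromen-6-yl]oxy}triisopropylsilane
Product: 22 triisopropyl{[(2R)-2-methyl-2-[(1E,3Z)-4-methyl-6-(2,6,6-trimethylcyclohex-1-en-1-yl)hexa-1,3-dien-1-yl]-3,4-dihydro-2H-chromen-6-yl]oxy}silane, via β-cyclogeranylbarium chloride 21 (not isolated)
Conditions: BaI2 (1.1 equiv per 2 Li), lithium biphenylide, THF, rt; 20 (2 equiv), −78 °C, 30 min; then 17 (1 equiv), THF, −78 °C; sat. NH4Cl
Reagents that add atoms: barium, [Ba]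
Why: Activated barium inserts into the allylic C–Cl bond of 20 at −78 °C, and the allylbarium 21 displaces bromide from the primary allylic carbon of 17 (SN2), forming the CH2–CH2 bond between the two allyl termini head-to-head. The closest known reaction type is the α,α′-selective cross-coupling of allylbarium reagents with allylic bromides used to join prenyl units, which keeps the olefin geometry of both partners. No ring is closed and no stereocentre is created; the remote C-2 centre of the chroman is not involved. The step needs α- over γ-attack of the nucleophile, SN2 over SN2′ attack on the electrophile, cross- over homo-coupling, and retention of the 1E,3Z-diene. α-Attack is secured because the γ-carbon of 21 is the fully substituted ring carbon C-2 (a quaternary centre would have to form) while the α-carbon is a free CH2, and SN2 attack because the bromide sits on a primary carbon whereas the far diene terminus is neopentylic next to the quaternary chroman carbon. Pre-forming 21 in excess at −78 °C before 17 is added should limit halogen–metal exchange and homo-coupling, and the cold, non-ionising medium leaves the Z-trisubstituted olefin untouched.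

Step 15
Reactants: 22 triisopropyl{[(2R)-2-methyl-2-[(1E,3Z)-4-methyl-6-(2,6,6-trimethylcyclohex-1-en-1-yl)hexa-1,3-dien-1-yl]-3,4-dihydro-2H-chromen-6-yl]oxy}silane
Product: 23 (2R)-2-methyl-2-[(1E,3Z)-4-methyl-6-(2,6,6-trimethylcyclohex-1-en-1-yl)hexa-1,3-dien-1-yl]-3,4-dihydro-2H-chromen-6-ol
Conditions: TBAF, THF, 0 °C; aq. NH4Cl
Reagents that add atoms: none
Why: Fluoride cleavage of the aryl silyl ether is non-acidic and should spare the acid-labile tertiary dienylic aryl ether and the Z,E-diene.

**Compound list**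

1 | 4-bromo-3-methylphenol | Cc1cc(O)ccc1Br | starting material
2 | (4-bromo-3-methylphenoxy)triisopropylsilane | Cc1cc(O[Si](C(C)C)(C(C)C)C(C)C)ccc1Br | intermediate
3 | [4-bromo-3-(bromomethyl)phenoxy]triisopropylsilane | BrCc1cc(O[Si](C(C)C)(C(C)C)C(C)C)ccc1Br | intermediate
4 | (S)-2-methylglycidol, (2S)-(2-methyloxiran-2-yl)methanol | OC[C@@]1(C)CO1 | starting material
5 | tert-butyldimethyl{[(2R)-2-methyloxiran-2-yl]methoxy}silane | CC(C)(C)[Si](C)(C)OC[C@@]1(C)CO1 | intermediate
6 | [2-bromo-5-(triisopropylsilyloxy)benzyl]magnesium bromide (benzylic Grignard reagent, not isolated) | Br[Mg]Cc1cc(O[Si](C(C)C)(C(C)C)C(C)C)ccc1Br | intermediate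
7 | (2R)-4-[2-bromo-5-(triisopropylsilyloxy)phenyl]-1-(tert-butyldimethylsilyloxy)-2-methylbutan-2-ol | CC(C)(C)[Si](C)(C)OC[C@@](O)(C)CCc1cc(O[Si](C(C)C)(C(C)C)C(C)C)ccc1Br | intermediate
8 | tert-butyldimethyl{[(2R)-2-methyl-6-(triisopropylsilyloxy)-3,4-dihydro-2H-chromen-2-yl]methoxy}silane | CC(C)(C)[Si](C)(C)OC[C@@]1(C)CCc2cc(O[Si](C(C)C)(C(C)C)C(C)C)ccc2O1 | intermediate
9 | [(2R)-2-methyl-6-(triisopropylsilyloxy)-3,4-dihydro-2H-chromen-2-yl]methanol | OC[C@@]1(C)CCc2cc(O[Si](C(C)C)(C(C)C)C(C)C)ccc2O1 | intermediate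
10 | (2R)-2-methyl-6-(triisopropylsilyloxy)-3,4-dihydro-2H-chromene-2-carbaldehyde | O=C[C@@]1(C)CCc2cc(O[Si](C(C)C)(C(C)C)C(C)C)ccc2O1 | intermediate
11 | 2-{(E)-2-[(2R)-2-methyl-6-(triisopropylsilyloxy)-3,4-dihydro-2H-chromen-2-yl]ethenyl}-4,4,5,5-tetramethyl-1,3,2-dioxaborolane | CC1(C)OB(/C=C/[C@@]2(C)CCc3cc(O[Si](C(C)C)(C(C)C)C(C)C)ccc3O2)OC1(C)C | intermediate
12 | prop-2-yn-1-ol | C#CCO | starting material
13 | bromomagnesium (Z)-3-(bromomagnesio)-2-methylprop-2-en-1-olate (chelated alkenylmagnesium alkoxide, not isolated) | Br[Mg]OC/C(C)=C\[Mg]Br | intermediate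
14 | (Z)-3-iodo-2-methylprop-2-en-1-ol | OC/C(C)=C\I | intermediate
15 | (2Z,4E)-2-methyl-5-[(2R)-2-methyl-6-(triisopropylsilyloxy)-3,4-dihydro-2H-chromen-2-yl]penta-2,4-dien-1-ol | OC/C(C)=C\C=C\[C@@]1(C)CCc2cc(O[Si](C(C)C)(C(C)C)C(C)C)ccc2O1 | intermediate
16 | (2Z,4E)-2-methyl-5-[(2R)-2-methyl-6-(triisopropylsilyloxy)-3,4-dihydro-2H-chromen-2-yl]penta-2,4-dien-1-yl methanesulfonate (allylic mesylate, not isolated) | CS(=O)(=O)OC/C(C)=C\C=C\[C@@]1(C)CCc2cc(O[Si](C(C)C)(C(C)C)C(C)C)ccc2O1 | intermediate
17 | {[(2R)-2-[(1E,3Z)-5-bromo-4-methylpenta-1,3-dien-1-yl]-2-methyl-3,4-dihydro-2H-chromen-6-yl]oxy}triisopropylsilane | BrC/C(C)=C\C=C\[C@@]1(C)CCc2cc(O[Si](C(C)C)(C(C)C)C(C)C)ccc2O1 | intermediate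
18 | β-cyclocitral, 2,6,6-trimethylcyclohex-1-ene-1-carbaldehyde | CC1=C(C=O)C(C)(C)CCC1 | starting material
19 | β-cyclogeraniol, (2,6,6-trimethylcyclohex-1-en-1-yl)methanol | CC1=C(CO)C(C)(C)CCC1 | intermediate
20 | β-cyclogeranyl chloride, 2-(chloromethyl)-1,3,3-trimethylcyclohex-1-ene | CC1=C(CCl)C(C)(C)CCC1 | intermediate
21 | [(2,6,6-trimethylcyclohex-1-en-1-yl)methyl]barium chloride (β-cyclogeranylbarium chloride, not isolated) | CC1=C(C[Ba]Cl)C(C)(C)CCC1 | intermediate
22 | triisopropyl{[(2R)-2-methyl-2-[(1E,3Z)-4-methyl-6-(2,6,6-trimethylcyclohex-1-en-1-yl)hexa-1,3-dien-1-yl]-3,4-dihydro-2H-chromen-6-yl]oxy}silane | CC1=C(CC/C(C)=C\C=C\[C@@]2(C)CCc3cc(O[Si](C(C)C)(C(C)C)C(C)C)ccc3O2)C(C)(C)CCC1 | intermediate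
23 | (2R)-2-methyl-2-[(1E,3Z)-4-methyl-6-(2,6,6-trimethylcyclohex-1-en-1-yl)hexa-1,3-dien-1-yl]-3,4-dihydro-2H-chromen-6-ol | CC1=C(CC/C(C)=C\C=C\[C@@]2(C)CCc3cc(O)ccc3O2)C(C)(C)CCC1 | target

**Step count and risks**

Total step count: 15. Longest linear sequence: 11 steps (steps 1, 2, 4, 5, 6, 7, 8, 10, 11, 14, 15).

Steps most likely to fail:

1. Step 14. Electron transfer from the allylbarium to the conjugated dienyl bromide could cause halogen–metal exchange and statistical homo-coupling, or the nucleophile could attack the diene in an SN2′ sense. The fallback replaces the free allyl metal by a sulfonyl-stabilised carbanion. It sets out from 20 and 17 and comes back at 22. Chloride 20 would be treated with sodium benzenesulfinate (DMF, rt) to give β-cyclogeranyl phenyl sulfone F1. Its lithio derivative (n-BuLi, THF/HMPA, −78 °C) would be alkylated with bromide 17 to give the coupled sulfone F2 (both epimers at the sulfonyl-bearing carbon). Reductive desulfonylation (6% Na/Hg, Na2HPO4, THF/MeOH, −20 °C) should then give 22.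

2. Step 11. Ionisation or reversible SN2′ addition of bromide during activation could transpose the allylic system or erode the Z-olefin. The fallback avoids a halide altogether. It sets out from 15 and comes back at 22. Dienol 15 would be converted with diethyl chlorophosphate and pyridine (CH2Cl2, 0 °C) into the allylic diethyl phosphate F3, which is formed without acid or halide ion and keeps the leaving group on the primary carbon. F3 would then be used in place of 17 as the electrophile toward barium reagent 21 (THF, −78 °C).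

3. Step 10. Transmetalation of the hindered alkenylboronate could be slow, allowing protodeboronation and palladium-mediated isomerisation of the Z-olefin. The fallback builds the Z-olefin by stereoselective olefination instead of cross-coupling. It sets out from 10 and comes back at 15. Horner–Wadsworth–Emmons reaction of aldehyde 10 with diethyl [2-(methoxy(methyl)amino)-2-oxoethyl]phosphonate (NaH, THF) should give the E-configured Weinreb enamide F4, and DIBAL-H (THF, −78 °C) the enal F5. Still–Gennari olefination of F5 with methyl 2-[bis(2,2,2-trifluoroethoxy)phosphoryl]propanoate (KHMDS, 18-crown-6, THF, −78 °C) should give the (2Z,4E)-dienoate F6, and DIBAL-H (CH2Cl2, −78 °C) would reduce it to 15.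

Further compounds
F1 | step 14 | β-cyclogeranyl phenyl sulfone, {[(2,6,6-trimethylcyclohex-1-en-1-yl)methyl]sulfonyl}benzene | CC1=C(CS(=O)(=O)c2ccccc2)C(C)(C)CCC1
F2 | step 14 | triisopropyl{[(2R)-2-methyl-2-[(1E,3Z)-4-methyl-6-(phenylsulfonyl)-6-(2,6,6-trimethylcyclohex-1-en-1-yl)hexa-1,3-dien-1-yl]-3,4-dihydro-2H-chromen-6-yl]oxy}silane (both epimers at C-6′) | CC1=C(C(C/C(C)=C\C=C\[C@@]2(C)CCc3cc(O[Si](C(C)C)(C(C)C)C(C)C)ccc3O2)S(=O)(=O)c2ccccc2)C(C)(C)CCC1
F3 | step 11 | diethyl (2Z,4E)-2-methyl-5-[(2R)-2-methyl-6-(triisopropylsilyloxy)-3,4-dihydro-2H-chromen-2-yl]penta-2,4-dien-1-yl phosphate | CCOP(=O)(OCC)OC/C(C)=C\C=C\[C@@]1(C)CCc2cc(O[Si](C(C)C)(C(C)C)C(C)C)ccc2O1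
F4 | step 10 | (E)-N-methoxy-N-methyl-3-[(2R)-2-methyl-6-(triisopropylsilyloxy)-3,4-dihydro-2H-chromen-2-yl]prop-2-enamide | CON(C)C(=O)/C=C/[C@@]1(C)CCc2cc(O[Si](C(C)C)(C(C)C)C(C)C)ccc2O1
F5 | step 10 | (E)-3-[(2R)-2-methyl-6-(triisopropylsilyloxy)-3,4-dihydro-2H-chromen-2-yl]prop-2-enal | O=C/C=C/[C@@]1(C)CCc2cc(O[Si](C(C)C)(C(C)C)C(C)C)ccc2O1
F6 | step 10 | methyl (2Z,4E)-2-methyl-5-[(2R)-2-methyl-6-(triisopropylsilyloxy)-3,4-dihydro-2H-chromen-2-yl]penta-2,4-dienoate | COC(=O)/C(C)=C\C=C\[C@@]1(C)CCc2cc(O[Si](C(C)C)(C(C)C)C(C)C)ccc2O1
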